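All runs come from a simulation with made-up constants, and the scatter is random.

7.14 turnovers per catalyst, call this N: at a loading of 14 mol%, that is what consuming the charged starting material takes. The flask asked about is the noon run itself, followed further.

| flask | starting material | gas | free catalyst | added ligand | remark | time |
|---|---|---|---|---|---|---|
| noon | 0.40 M | 200 mM (held) | 14 mol% | 310 mM | the very flask that is asked about, followed so far |  |
| flask | 0.40 M | 200 mM (held) | 14 mol% | 310 mM |  | 15 min |

noon run (percent of the starting material charged)

| time / min | target / % | starting material / % |
|---|---|---|
| 0.333 | 5.4 | 94.1 |
| 0.667 | 17.4 | 81.4 |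
| 1.00 | 32.0 | 66.9 |
| 1.50 | 52.4 | 47.2 |
| 2.50 | 82.7 | 17.7 |
| 5.00 | 99.3 | 0 |

(each reading ± 0.5 percentage points)

- at the start none of the gas is in solution
- the reaction counts as stopped when no species that holds the starting material changes by six tenths of a point or more over the second half of the time

- which holds at 15 min: what has brought the reaction to rest, or that it has not come to rest (it is still moving / no working catalyst is left / forward and back rates have come level / all of the starting material has reacted)
- the target standing at 15 min, as a percentage of the starting material charged

Two chemists dispute it. The second points to the added ligand, 5.54 times the catalyst charged, and to a target still 0.7 percentage points short of full at 5.00 min. She expects a throttled catalyst, still creeping at 15 min. The first made the forecast: all of the starting material has reacted, with the target at 99.7 %, since “the rate shows no sign of flagging”.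

My own count sides with him. Between 1.00 min and 2.50 min the starting material fell from 66.9 % to 17.7 %, which reads as a pace r of 2.34 min⁻¹ per catalyst charged. The added ligand stood in that same flask, so whatever it costs is already inside r. The turnover margin M, turnovers on offer by the asked time over turnovers demanded, r·t/N, is 4.92. So I expect the flask to finish, but my count caps the target at the charge and gives no finer figure; 99.7 % is the forecast's number.

The simulation gives all of the starting material has reacted, with the target at 100 % and starting material, the limiting reagent, at 0 % at 15.0 min.

    coupling partner + free catalyst → catalyst intermediate A (k = 2.96 M⁻¹ s⁻¹)
    catalyst intermediate A ⇌ catalyst intermediate B (K = 2.13, k = 0.566 s⁻¹)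
    starting material + catalyst intermediate B ⇌ catalyst intermediate C (K = 1.27 M⁻¹, k = 46.9 M⁻¹ s⁻¹)
    catalyst intermediate C → free catalyst + target (k = 0.642 s⁻¹)
    gas ⇌ coupling partner, rate k5*(csat - [coupling partner]) (kL = 0.0272 s⁻¹)
    free catalyst + added ligand ⇌ idle complex (K = 3.90 M⁻¹, k = 1.04 M⁻¹ s⁻¹)

The second chemist's idle complex does form: it holds 22.0 % of the catalyst at 1.50 min, a time inside the stretch that gave r. A target short of full at 15 min, as she expected, has its region at low loading: at 2.4 mol% of free catalyst, all else held, the target has moved by 5 points, and M there, at the noon pace, reckons 0.842. The neighbouring flask with 35 mol% of free catalyst needs 2.86 turnovers, so at the noon pace its M is 12.3. That neighbouring flask ends with the target at 100 % and starting material at 0 %.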